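Late in a run target is still leaking to over-reaction product at 0.017 s⁻¹, while cross product has no step out, so the meeting asked what each recipe commits to cross product.

the same everywhere: gas 2.3 mM (held); time 80 s

| charge | starting material | second substrate | remark |
|---|---|---|---|
| Monday's | 21 mM | 10.5 mM (fed, over 1.0 min) | all else is in the flask from the start; the feed brings no volume worth counting |
| Sunday's | 21 mM | 10.5 mM (fed, over 15 s) | all else is in the flask from the start; the feed brings no volume worth counting |
| Thursday's | 21 mM (fed, over 1.0 min) | 10.5 mM | all else is in the flask from the start; the feed brings no volume worth counting |
| Friday's | 21 mM | 10.5 mM (in portions, 5, over 1.0 min) | first portion at the start, last at 1.0 min |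
| Saturday's | 21 mM | 10.5 mM | everything together at the start |

    starting material + partner → target (k1 = 23 L mol⁻¹ s⁻¹)
    second substrate + partner → second product (k2 = 24 L mol⁻¹ s⁻¹)
    starting material + second substrate → cross product (k3 = 11 L mol⁻¹ s⁻¹)
    gas ⇌ partner, rate k4*(csat - [partner]) (k4 = 0.20 s⁻¹, csat = 2.3 mM)
    target → over-reaction product (k5 = 0.017 s⁻¹)
    target ⇌ isomer of the product (K6 = 0.95, k6 = 0.0058 s⁻¹)

- at the start none of partner is dissolved
- run time (Monday's): 80 s

- the flask with the highest share of target in target plus cross product ("all alike" if they lie within 1.5 percentage points) (Monday's / Sunday's / Thursday's / Friday's / Saturday's / all alike)
- share of target in target plus cross product at the end, Monday's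
- share of target in target plus cross product at the end, Sunday's
- share of target in target plus cross product at the end, Thursday's
- share of target in target plus cross product at the end, Friday's
- share of target in target plus cross product at the end, Saturday's

**Minutes.** One member argued for dosing second substrate, since the slow feed lasts 14 of its lifetimes against everything charged. Another objected that starting material stands in the flask during that feed, so each portion still meets it, and she asked to see the fate of second substrate reckoned.

I reckoned it as secretary. Second substrate has two exits: 0.231 s⁻¹ toward starting material as charged and 0.0552 s⁻¹ toward partner at saturation, 2.3 mM. The first is faster. I called the cross share the exit rate toward starting material divided by the sum of both exit rates, 80.7% here; it moves with the concentrations, while the selectivity factor, the ratio of the rate constants of the two exits, stands at 0.458. The fraction left for second product is then 19.3%. For Saturday's that puts cross product near 40.4% of the charged starting material.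

Thursday's needed a different starting amount. Second substrate lives 18.1 s against partner at saturation, and in that time the feed brings 6.34 mM of starting material, if none has reacted. The cross share there is 55.8%, which gives 27.9% for Thursday's, less than for Saturday's. My reckoning stopped there. It gives no share of target, and it covers two flasks.

The forecast was then read out. It named Thursday's, with Monday's at 40%, Sunday's at 32.5%, Thursday's at 53.5%, Friday's at 43% and Saturday's at 30%. Its ground was that “late-fed starting material meets little second substrate”.

**Result.** The simulation gives Thursday's as the highest, with Monday's at 41.4%, Sunday's at 31.7%, Thursday's at 52.4%, Friday's at 42.4% and Saturday's at 29.9%.

In Saturday's the reckoned cross product of 40.4% stands against 45.3% of the charged starting material in the flask, and in Thursday's the reckoned 27.9% stands against 26.4%; in Saturday's 94% of the cross step's turnover lies within the first 16.0 s, and at 24.1 s starting material has a half-life of 25 s on the path to target, shorter than the 190 s on the path to cross product. The neighbour of Saturday's with 8.4 mM of starting material has its cross share down at 62.6%, which gives 78.3% of that smaller charge, and its run ends with cross product at 69.0%.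

The rate constants are invented; the flask was simulated.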